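**Retrosynthetic overview**
1. Target 21 ⇐ selective C4 acetylation ⇐ Luche reduction of the C4 ketone (sets 4R, cis to the C2 phenyl) ⇐ allylic oxidation at C5 ⇐ desilylation of bicycle 17.
2. Bicycle 17 ⇐ acyclic chain 14 in one pot: Claisen ring closure C4a–C8a (ring A, the carbocycle), then oxa-Michael closure O1–C2 (ring C, the pyran). This copies the chalcone-synthase / chalcone-isomerase sequence of flavonoid biosynthesis.
3. Enabling feature: ring C is a vinylogous ester O1–C8a=C4a–C(=O), with C8a at the carboxylic acid oxidation level and C2 the benzylic β-carbon of a C4 carbonyl once C4–OAc is raised to the ketone. Holding C5 as a silyl ether (lower oxidation level, restored in step 10) leaves the C8a enol as the only oxygen that can reach C2.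
4. Chain 14 ⇐ aldehyde 10 + benzylideneacetone (aldol, C4a–C5). Aldehyde 10 ⇐ lactic acid dioxolanone 3 + 2,2-dimethylbut-3-enal 6 (aldol sets C7 and C8; the dioxolanone ring later serves as the activated acyl donor at C8a and is lost as pivalaldehyde).
5. Ring order: temporary dioxolanone → ring A → ring C.

Key step: step 8

Remark: chromene numbering (O1, C2, C3, C4, C4a, C5, C6, C7, C8, C8a) is used for all intermediates. The target is read as (2R,4R,7R,8R), with phenyl, acetoxy and both hydroxyls on one face. The temporary C5 carbinol in 13–18 is carried as an epimer mixture because step 10 oxidises it.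

**Step 1**
Reactants: 1 (S)-lactic acid; 2 pivalaldehyde
Product: 3 (2S,5S)-2-tert-butyl-5-methyl-1,3-dioxolan-4-one
Conditions: cat. TsOH, cat. H2SO4, pentane, reflux, Dean–Stark; crystallisation from pentane/Et2O, −78 °C
Reagents that add atoms: none
Why: Acid-catalysed acetalisation with azeotropic water removal should give the cis-dioxolanone as the thermodynamic major isomer, the lactate centre being untouched and the minor trans acetal being removed by low-temperature crystallisation.

**Step 2**
Reactants: 4 prenyl chloride (1-chloro-3-methylbut-2-ene)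
Product: 6 2,2-dimethylbut-3-enal, via prenylmagnesium chloride 5 (not isolated)
Conditions: Mg, THF, 0 °C; DMF, −20 → 0 °C; aq. HCl
Reagents that add atoms: N,N-dimethylformamide CN(C)C=O
Why: Bouveault-type formylation of the allylic Grignard reagent, which should react through its γ-carbon (SE2′) so that the formyl group ends on the quaternary carbon.

**Step 3**
Reactants: 3 (2S,5S)-2-tert-butyl-5-methyl-1,3-dioxolan-4-one; 6 2,2-dimethylbut-3-enal
Product: 8 (2S,5R)-2-tert-butyl-5-[(1R)-1-hydroxy-2,2-dimethylbut-3-enyl]-5-methyl-1,3-dioxolan-4-one, via lithium enolate 7 (not isolated)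
Conditions: LiN(iPr)2 (commercial solution), THF, −78 °C; then 6, −78 °C; AcOH, −78 °C
Reagents that add atoms: none
Why: Aldol addition of the lactate dioxolanone enolate (self-regeneration of stereocentres): the tert-butyl group blocks one enolate face so that C8 forms with overall retention (8R), and a closed Zimmerman–Traxler chair with the bulky aldehyde substituent equatorial and the enolate methyl cis to O–Li should give the methyl/hydroxyl-syn adduct, that is 7R.

**Step 4**
Reactants: 8 (2S,5R)-2-tert-butyl-5-[(1R)-1-hydroxy-2,2-dimethylbut-3-enyl]-5-methyl-1,3-dioxolan-4-one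
Product: 9 (2S,5R)-2-tert-butyl-5-[(1R)-2,2-dimethyl-1-(triethylsilyloxy)but-3-enyl]-5-methyl-1,3-dioxolan-4-one
Conditions: Et3SiOTf, 2,6-lutidine, CH2Cl2, 0 °C
Reagents that add atoms: triethylsilyl triflate CC[Si](CC)(CC)OS(=O)(=O)C(F)(F)F
Why: Silyl triflate silylation of the hindered C7 alcohol, so that no C7 alkoxide can trigger retro-aldol cleavage in the later base steps.

**Step 5**
Reactants: 9 (2S,5R)-2-tert-butyl-5-[(1R)-2,2-dimethyl-1-(triethylsilyloxy)but-3-enyl]-5-methyl-1,3-dioxolan-4-one
Product: 10 (3R)-3-[(2S,4R)-2-tert-butyl-4-methyl-5-oxo-1,3-dioxolan-4-yl]-2,2-dimethyl-3-(triethylsilyloxy)propanal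
Conditions: O3, CH2Cl2, −78 °C; PPh3
Reagents that add atoms: ozone [O-][O+]=O
Why: Ozonolysis with reductive work-up cleaves the only alkene to the non-enolisable C5 aldehyde, the silyl ether and the dioxolanone being inert to ozone.

**Step 6**
Reactants: 11 (E)-4-phenylbut-3-en-2-one (benzylideneacetone); 10 (3R)-3-[(2S,4R)-2-tert-butyl-4-methyl-5-oxo-1,3-dioxolan-4-yl]-2,2-dimethyl-3-(triethylsilyloxy)propanal
Product: 13 (2S,5R)-2-tert-butyl-5-[(1R,6E)-3-hydroxy-2,2-dimethyl-5-oxo-7-phenyl-1-(triethylsilyloxy)hept-6-enyl]-5-methyl-1,3-dioxolan-4-one (C5 epimer mixture), via lithium dienolate 12 (not isolated)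
Conditions: LiN(iPr)2 (commercial solution), THF, −78 °C; then 10, −78 °C; AcOH, −78 °C
Reagents that add atoms: none
Why: Kinetic deprotonation of the methyl group gives the cross-conjugated lithium dienolate, which should undergo aldol addition to the aldehyde far faster than Claisen attack on the hindered dioxolanone carbonyl, the cold quench preventing lactonisation of the aldolate onto C8a and the new C5 carbinol being a temporary centre formed without control.

**Step 7**
Reactants: 13 (2S,5R)-2-tert-butyl-5-[(1R,6E)-3-hydroxy-2,2-dimethyl-5-oxo-7-phenyl-1-(triethylsilyloxy)hept-6-enyl]-5-methyl-1,3-dioxolan-4-one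
Product: 14 (2S,5R)-2-tert-butyl-5-[(1R,6E)-2,2-dimethyl-5-oxo-7-phenyl-1,3-bis(triethylsilyloxy)hept-6-enyl]-5-methyl-1,3-dioxolan-4-one (C5 epimer mixture)
Conditions: Et3SiOTf, 2,6-lutidine, CH2Cl2, −78 °C
Reagents that add atoms: triethylsilyl triflate CC[Si](CC)(CC)OS(=O)(=O)C(F)(F)F
Why: Low-temperature silyl triflate protection of the β-hydroxy ketone blocks the C5 oxygen, which would otherwise add to C2 itself, and so reserves C2 for O1.

**Step 8**
Reactants: 14 (2S,5R)-2-tert-butyl-5-[(1R,6E)-2,2-dimethyl-5-oxo-7-phenyl-1,3-bis(triethylsilyloxy)hept-6-enyl]-5-methyl-1,3-dioxolan-4-one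
Product: 17 (2R,7R,8R)-8-hydroxy-6,6,8-trimethyl-2-phenyl-5,7-bis(triethylsilyloxy)-2,3,5,6,7,8-hexahydro-4H-chromen-4-one (C5 epimer mixture), via lithium enolate 15 (not isolated), via enolised acylcyclohexanone 16 (not isolated)
Conditions: LiN(SiMe3)2 (2.2 equiv), THF, −78 → −30 °C; AcOH; then quinidine- or quinine-derived 3,5-bis(trifluoromethyl)phenyl squaramide (10 mol %, the pseudo-enantiomer that gives 2R), toluene, 0 °C → rt
Reagents that add atoms: none
Why: LiN(SiMe3)2 removes a C4a proton (the only enolisable position) and enolate 15 attacks the α-oxygenated, ring-activated dioxolanone carbonyl C8a in an intramolecular Claisen (Dieckmann-type) acylation, the laboratory copy of the chalcone-synthase ring closure; collapse of the tetrahedral intermediate expels the hemiacetal alkoxide, which sheds pivalaldehyde and leaves the C8 hydroxyl and the lithium chelate of diketone 16. After neutralisation the C8a enol hydroxyl adds to C2 of the cinnamoyl unit, the chalcone-to-flavanone oxa-Michael closure, for which the closest known reaction type is the flavanone- and chromanone-forming oxa-Michael cyclisation under bifunctional cinchona squaramide or thiourea catalysis. Ring A is closed through the C4a–C8a bond in a 6-exo-trig (enolexo) mode, favoured by the C6 gem-dimethyl group, and ring C through the O1–C2 bond in a 6-endo-trig mode. C2 is the only new stereocentre kept in the target; it is too far from C7 and C8 for substrate control, so it is set by the catalyst, whose squaramide should bind the C4 carbonyl while the quinuclidine shuttles the enol proton, the pseudo-enantiomer being chosen to deliver O1 to the enone face that gives 2R. The step needs O1-versus-O5 regioselectivity and acylation ahead of β-elimination: with C5 held as a silyl ether the C8a enol is the only oxygen that can reach C2 through a six-membered transition state (the C8 hydroxyl would need a seven-membered one), and the six-membered acylation of the activated acyl donor at low temperature should outrun loss of the C5 silyloxy group.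

**Step 9**
Reactants: 17 (2R,7R,8R)-8-hydroxy-6,6,8-trimethyl-2-phenyl-5,7-bis(triethylsilyloxy)-2,3,5,6,7,8-hexahydro-4H-chromen-4-one
Product: 18 (2R,7R,8R)-5,7,8-trihydroxy-6,6,8-trimethyl-2-phenyl-2,3,5,6,7,8-hexahydro-4H-chromen-4-one (C5 epimer mixture)
Conditions: HF·pyridine, pyridine, THF, 0 °C → rt
Reagents that add atoms: none
Why: Fluoride-mediated cleavage of both triethylsilyl ethers under buffered conditions that avoid the base-induced retro-oxa-Michael opening of the dihydropyranone.

**Step 10**
Reactants: 18 (2R,7R,8R)-5,7,8-trihydroxy-6,6,8-trimethyl-2-phenyl-2,3,5,6,7,8-hexahydro-4H-chromen-4-one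
Product: 19 (2R,7R,8R)-7,8-dihydroxy-6,6,8-trimethyl-2-phenyl-2,3,7,8-tetrahydro-4H-chromene-4,5(6H)-dione
Conditions: MnO2, CH2Cl2, rt
Reagents that add atoms: none
Why: Manganese dioxide oxidation should be selective for the allylic C5 carbinol (attached to C4a of the enol ether double bond) over the hindered non-allylic C7 hydroxyl and the tertiary C8 hydroxyl, and it converges both C5 epimers on one dione under neutral conditions.

**Step 11**
Reactants: 19 (2R,7R,8R)-7,8-dihydroxy-6,6,8-trimethyl-2-phenyl-2,3,7,8-tetrahydro-4H-chromene-4,5(6H)-dione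
Product: 20 (2R,4R,7R,8R)-4,7,8-trihydroxy-6,6,8-trimethyl-2-phenyl-2,3,4,6,7,8-hexahydro-5H-chromen-5-one
Conditions: NaBH4, CeCl3·7H2O, MeOH, −78 °C
Reagents that add atoms: none
Why: Luche reduction, in which hydride should attack the unhindered C4 carbonyl in preference to the C5 carbonyl flanked by the gem-dimethyl carbon, and axial delivery on the half-chair with the C2 phenyl pseudo-equatorial should give the 2,4-cis alcohol (4R), as in flavanone to cis-flavan-4-ol reductions.

**Step 12**
Reactants: 20 (2R,4R,7R,8R)-4,7,8-trihydroxy-6,6,8-trimethyl-2-phenyl-2,3,4,6,7,8-hexahydro-5H-chromen-5-one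
Product: 21 (2R,4R,7R,8R)-7,8-dihydroxy-6,6,8-trimethyl-5-oxo-2-phenyl-3,4,5,6,7,8-hexahydro-2H-chromen-4-yl acetate
Conditions: Ac2O (1.1 equiv), pyridine, cat. DMAP, CH2Cl2, −20 → 0 °C
Reagents that add atoms: acetic anhydride CC(=O)OC(C)=O
Why: Nucleophile-catalysed acylation that should discriminate the accessible secondary C4 hydroxyl from the C7 hydroxyl buried between two quaternary carbons and from the tertiary C8 hydroxyl.

**Compound list**
1 | (S)-lactic acid | C[C@H](O)C(=O)O | starting material
2 | pivalaldehyde | CC(C)(C)C=O | starting material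
3 | (2S,5S)-2-tert-butyl-5-methyl-1,3-dioxolan-4-one | C[C@@H]1O[C@H](C(C)(C)C)OC1=O | intermediate
4 | prenyl chloride | CC(C)=CCCl | starting material
5 | prenylmagnesium chloride | CC(C)=CC[Mg]Cl | intermediate
6 | 2,2-dimethylbut-3-enal | C=CC(C)(C)C=O | intermediate
7 | lithium enolate of 3 | CC1=C(O[Li])O[C@@H](C(C)(C)C)O1 | intermediate
8 | (2S,5R)-2-tert-butyl-5-[(1R)-1-hydroxy-2,2-dimethylbut-3-enyl]-5-methyl-1,3-dioxolan-4-one | C[C@]1([C@H](O)C(C)(C)C=C)O[C@H](C(C)(C)C)OC1=O | intermediate
9 | triethylsilyl ether of 8 | C[C@]1([C@H](O[Si](CC)(CC)CC)C(C)(C)C=C)O[C@H](C(C)(C)C)OC1=O | intermediate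
10 | (3R)-3-[(2S,4R)-2-tert-butyl-4-methyl-5-oxo-1,3-dioxolan-4-yl]-2,2-dimethyl-3-(triethylsilyloxy)propanal | C[C@]1([C@H](O[Si](CC)(CC)CC)C(C)(C)C=O)O[C@H](C(C)(C)C)OC1=O | intermediate
11 | (E)-4-phenylbut-3-en-2-one | CC(=O)/C=C/c1ccccc1 | starting material
12 | lithium (E)-4-phenylbuta-1,3-dien-2-olate | C=C(O[Li])/C=C/c1ccccc1 | intermediate
13 | β-hydroxy enone, C5 epimer mixture (name in step 6) | O=C(/C=C/c1ccccc1)CC(O)C(C)(C)[C@@H](O[Si](CC)(CC)CC)[C@@]1(C)O[C@H](C(C)(C)C)OC1=O | intermediate
14 | bis(triethylsilyl) ether, C5 epimer mixture (name in step 7) | O=C(/C=C/c1ccccc1)CC(O[Si](CC)(CC)CC)C(C)(C)[C@@H](O[Si](CC)(CC)CC)[C@@]1(C)O[C@H](C(C)(C)C)OC1=O | intermediate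
15 | lithium enolate of 14 at C4a | [Li]OC(/C=C/c1ccccc1)=CC(O[Si](CC)(CC)CC)C(C)(C)[C@@H](O[Si](CC)(CC)CC)[C@@]1(C)O[C@H](C(C)(C)C)OC1=O | intermediate
16 | (5R,6R)-6-hydroxy-4,4,6-trimethyl-2-[(E)-3-phenylprop-2-enoyl]-3,5-bis(triethylsilyloxy)cyclohexan-1-one, drawn as its C8a enol | O=C(/C=C/c1ccccc1)C1=C(O)[C@](C)(O)[C@H](O[Si](CC)(CC)CC)C(C)(C)C1O[Si](CC)(CC)CC | intermediate
17 | (2R,7R,8R)-8-hydroxy-6,6,8-trimethyl-2-phenyl-5,7-bis(triethylsilyloxy)-2,3,5,6,7,8-hexahydro-4H-chromen-4-one, C5 epimer mixture | O=C1C[C@H](c2ccccc2)OC2=C1C(O[Si](CC)(CC)CC)C(C)(C)[C@@H](O[Si](CC)(CC)CC)[C@@]2(C)O | intermediate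
18 | (2R,7R,8R)-5,7,8-trihydroxy-6,6,8-trimethyl-2-phenyl-2,3,5,6,7,8-hexahydro-4H-chromen-4-one, C5 epimer mixture | O=C1C[C@H](c2ccccc2)OC2=C1C(O)C(C)(C)[C@@H](O)[C@@]2(C)O | intermediate
19 | (2R,7R,8R)-7,8-dihydroxy-6,6,8-trimethyl-2-phenyl-2,3,7,8-tetrahydro-4H-chromene-4,5(6H)-dione | O=C1C[C@H](c2ccccc2)OC2=C1C(=O)C(C)(C)[C@@H](O)[C@@]2(C)O | intermediate
20 | (2R,4R,7R,8R)-4,7,8-trihydroxy-6,6,8-trimethyl-2-phenyl-2,3,4,6,7,8-hexahydro-5H-chromen-5-one | O[C@@H]1C[C@H](c2ccccc2)OC2=C1C(=O)C(C)(C)[C@@H](O)[C@@]2(C)O | intermediate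
21 | (2R,4R,7R,8R)-7,8-dihydroxy-6,6,8-trimethyl-5-oxo-2-phenyl-3,4,5,6,7,8-hexahydro-2H-chromen-4-yl acetate | CC(=O)O[C@@H]1C[C@H](c2ccccc2)OC2=C1C(=O)C(C)(C)[C@@H](O)[C@@]2(C)O | target

**Step count and risks**
Total steps: 12. Longest linear sequence: 11 (steps 2–12, from prenyl chloride); step 1 is a one-step branch.

Steps most likely to fail:

1. Step 8. The catalyst may fail to differentiate the two faces of C2 in the reversible oxa-Michael closure, so that C2 forms unselectively. The C4a enolate may also expel the C5 silyloxy group before it acylates. The fallback sets out from 10 and returns to the route at 17; it removes the stereochemical demand from the ring closure. The kinetic lithium enolate of commercial (E)-4-methoxybut-3-en-2-one (LiN(iPr)2, THF, −78 °C) is added to 10 to give the β-hydroxy methoxyenone F1, which Et3SiOTf and 2,6-lutidine convert into the bis(triethylsilyl) ether F2. LiN(SiMe3)2 then effects the same Claisen ring closure, and on acidification with AcOH the C8a enol adds to the methoxyenone and eliminates methanol. This forms the same C4a–C8a and O1–C2 bonds without a stereocentre and gives the fused 4-pyranone F3. C2 is then set by the enantioselective conjugate addition of phenylboronic acid to the chromone-type enone, catalysed by divalent palladium (Pd(OCOCF3)2, t-BuPyOX ligand of the enantiomeric series that gives 2R, NH4PF6, water, 1,2-dichloroethane, 60 °C). This delivers 17.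

2. Step 3. The two faces of the hindered aldehyde may be poorly differentiated in the aldol transition state, and retro-aldol equilibration of the congested aldolate may add to this, so that C7 forms as a mixture. The fallback sets out from the crude step 3 product (8 together with its C7 epimer) and returns to the route at 8; it sets C7 by hydride delivery instead of by the aldol. Dess–Martin periodinane in CH2Cl2 converges both epimers on the ketone F4. Reduction with Zn(BH4)2 in Et2O at −78 °C through the zinc chelate of the ketone and the lactone carbonyl should deliver hydride anti to the C8 methyl and give 8 with the 7R configuration.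

3. Step 11. Hydride may be delivered to the wrong carbonyl (C5), or the vinylogous triketone may open by retro-oxa-Michael reaction under the basic borohydride conditions, which would scramble C2 and the O1/O5 regiochemistry. The fallback sets out from 17 and returns to the route at 21; it inverts the redox order so that only one ketone is present during reduction. Luche reduction of 17 (NaBH4, CeCl3·7H2O, MeOH, −78 °C) gives the cis allylic alcohol F5. Ac2O and pyridine give the acetate F6. Buffered desilylation (Bu4NF, AcOH, THF, 0 °C) gives the triol acetate F7. MnO2 in CH2Cl2 then oxidises the allylic C5 carbinol to give 21 directly.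

**Further compounds**
F1 | step 8 | (2S,5R)-2-tert-butyl-5-[(1R,6E)-3-hydroxy-7-methoxy-2,2-dimethyl-5-oxo-1-(triethylsilyloxy)hept-6-enyl]-5-methyl-1,3-dioxolan-4-one (C5 epimer mixture) | CO/C=C/C(=O)CC(O)C(C)(C)[C@@H](O[Si](CC)(CC)CC)[C@@]1(C)O[C@H](C(C)(C)C)OC1=O
F2 | step 8 | (2S,5R)-2-tert-butyl-5-[(1R,6E)-7-methoxy-2,2-dimethyl-5-oxo-1,3-bis(triethylsilyloxy)hept-6-enyl]-5-methyl-1,3-dioxolan-4-one (C5 epimer mixture) | CO/C=C/C(=O)CC(O[Si](CC)(CC)CC)C(C)(C)[C@@H](O[Si](CC)(CC)CC)[C@@]1(C)O[C@H](C(C)(C)C)OC1=O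
F3 | step 8 | (7R,8R)-8-hydroxy-6,6,8-trimethyl-5,7-bis(triethylsilyloxy)-5,6,7,8-tetrahydro-4H-chromen-4-one (C5 epimer mixture) | O=C1C=COC2=C1C(O[Si](CC)(CC)CC)C(C)(C)[C@@H](O[Si](CC)(CC)CC)[C@@]2(C)O
F4 | step 3 | (2S,5R)-2-tert-butyl-5-(2,2-dimethylbut-3-enoyl)-5-methyl-1,3-dioxolan-4-one | C[C@]1(C(=O)C(C)(C)C=C)O[C@H](C(C)(C)C)OC1=O
F5 | step 11 | (2R,4R,7R,8R)-6,6,8-trimethyl-2-phenyl-5,7-bis(triethylsilyloxy)-3,4,5,6,7,8-hexahydro-2H-chromene-4,8-diol (C5 epimer mixture) | O[C@@H]1C[C@H](c2ccccc2)OC2=C1C(O[Si](CC)(CC)CC)C(C)(C)[C@@H](O[Si](CC)(CC)CC)[C@@]2(C)O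
F6 | step 11 | (2R,4R,7R,8R)-8-hydroxy-6,6,8-trimethyl-2-phenyl-5,7-bis(triethylsilyloxy)-3,4,5,6,7,8-hexahydro-2H-chromen-4-yl acetate (C5 epimer mixture) | CC(=O)O[C@@H]1C[C@H](c2ccccc2)OC2=C1C(O[Si](CC)(CC)CC)C(C)(C)[C@@H](O[Si](CC)(CC)CC)[C@@]2(C)O
F7 | step 11 | (2R,4R,7R,8R)-5,7,8-trihydroxy-6,6,8-trimethyl-2-phenyl-3,4,5,6,7,8-hexahydro-2H-chromen-4-yl acetate (C5 epimer mixture) | CC(=O)O[C@@H]1C[C@H](c2ccccc2)OC2=C1C(O)C(C)(C)[C@@H](O)[C@@]2(C)O
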